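The quaternary carbon C6 of the 1,2-dioxane ring carries peroxide oxygen O1 and is therefore a masked ketone, so its bond to the side-chain methylene C7 is made as an acyl–alkyl bond. A Fukuyama coupling unites the complete (E,E)-dienyl side chain, as a primary alkylzinc iodide, with an open-chain thioester–enoate holding C1–C6 and the C4 methyl centre. The resulting acyclic keto-enoate contains neither the dioxane ring nor a peroxide. Hydrogen peroxide then bridges C6 (methoxy peroxyketal) and C3 (oxa-Michael closure), and axial delivery of methyl to the cyclic peroxycarbenium ion sets C6. Saponification ends the route.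

Key step: step 12

Remark: ring atoms are numbered O1, O2, C3 (bearing CH2CO2H), C4, C5, C6, and the side chain runs from C7 (the CH2 on C6) through C8 (CHMe) to C14 (CH2Ph); acyclic intermediates keep this numbering. Both enantiomers of 4-benzyl-3-propanoyl-1,3-oxazolidin-2-one are taken as commercial. Compounds 25 and 26 are carried as C6-epimer mixtures, which converge in step 15.

Step 1
Reactants: 1 (4S)-4-benzyl-3-propanoyl-1,3-oxazolidin-2-one; 2 3-bromoprop-1-yne (propargyl bromide)
Product: 3 (4S)-4-benzyl-3-[(2R)-2-methylpent-4-ynoyl]-1,3-oxazolidin-2-one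
Conditions: NaHMDS, THF, −78 °C; then 2, −78 to −40 °C
Reagents that add atoms: none
Why: Evans asymmetric alkylation: the chelated (Z)-sodium enolate is alkylated on the face opposite the benzyl group, which should set the (R)-methyl centre that becomes C8.

Step 2
Reactants: 3 (4S)-4-benzyl-3-[(2R)-2-methylpent-4-ynoyl]-1,3-oxazolidin-2-one
Product: 4 (2R)-2-methylpent-4-yn-1-ol
Conditions: LiBH4, Et2O, H2O (1 equiv), 0 °C
Reagents that add atoms: none
Why: Reductive cleavage of the N-acyloxazolidinone with LiBH4 (hydride attack at the exocyclic carbonyl) should free the primary alcohol without touching the stereocentre or the alkyne.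

Step 3
Reactants: 4 (2R)-2-methylpent-4-yn-1-ol
Product: 6 (2R,4E)-5-iodo-2,4-dimethylpent-4-en-1-ol, via alkenylalane 5 (not isolated)
Conditions: Me3Al (3 equiv), Cp2ZrCl2 (cat.), CH2Cl2, 0 °C to rt; then I2, THF, −30 to 0 °C
Reagents that add atoms: trimethylaluminium C[Al](C)C; iodine II
Why: Negishi zirconium-catalysed carboalumination adds methyl and aluminium syn across the terminal alkyne with methyl on the internal carbon, and iodinolysis of the C–Al bond with retention should give the (E)-alkenyl iodide.

Step 4
Reactants: 6 (2R,4E)-5-iodo-2,4-dimethylpent-4-en-1-ol; 7 ethynyltrimethylsilane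
Product: 9 (2R,4E)-2,4-dimethylhept-4-en-6-yn-1-ol, via silylated enyne 8 (not isolated)
Conditions: PdCl2(PPh3)2 (cat.), CuI (cat.), Et3N, THF, rt; then K2CO3 (cat.), MeOH, rt
Reagents that add atoms: none
Why: Sonogashira coupling retains the alkene geometry, and the silyl group is then removed by base-catalysed methanolysis in the same flask.

Step 5
Reactants: 9 (2R,4E)-2,4-dimethylhept-4-en-6-yn-1-ol; 10 benzyl chloride
Product: 12 (2R,4E,6E)-2,4,6-trimethyl-8-phenylocta-4,6-dien-1-ol, via dienylalane 11 (not isolated)
Conditions: Me3Al (3 equiv), Cp2ZrCl2 (cat.), CH2Cl2, rt; then 10, Pd(PPh3)4 (cat.), THF, rt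
Reagents that add atoms: trimethylaluminium C[Al](C)C
Why: A second Negishi syn-carboalumination at the terminal alkyne of the enyne, followed by palladium-catalysed cross-coupling of the alkenylalane with benzyl chloride, both with retention, should give the (4E,6E)-diene.

Step 6
Reactants: 12 (2R,4E,6E)-2,4,6-trimethyl-8-phenylocta-4,6-dien-1-ol
Product: 13 [(2E,4E,7R)-8-iodo-3,5,7-trimethylocta-2,4-dien-1-yl]benzene
Conditions: PPh3, I2, imidazole, CH2Cl2, 0 °C
Reagents that add atoms: iodine II
Why: Appel-type iodination converts the primary alcohol by SN2 at CH2 and should leave the adjacent stereocentre and the diene untouched.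

Step 7
Reactants: 14 (4R)-4-benzyl-3-propanoyl-1,3-oxazolidin-2-one; 15 tert-butyl bromoacetate
Product: 16 tert-butyl (3S)-4-[(4R)-4-benzyl-2-oxo-1,3-oxazolidin-3-yl]-3-methyl-4-oxobutanoate
Conditions: NaHMDS, THF, −78 °C; then 15, −78 to −40 °C
Reagents that add atoms: none
Why: Evans asymmetric alkylation with the enantiomeric auxiliary should set the (S)-methyl centre that becomes C4, the benzyl group again shielding one enolate face.

Step 8
Reactants: 16 tert-butyl (3S)-4-[(4R)-4-benzyl-2-oxo-1,3-oxazolidin-3-yl]-3-methyl-4-oxobutanoate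
Product: 17 tert-butyl (3S)-4-hydroxy-3-methylbutanoate
Conditions: LiBH4, THF, MeOH (1 equiv), 0 °C
Reagents that add atoms: none
Why: Reductive cleavage of the imide with LiBH4 is chemoselective because the hindered tert-butyl ester should survive at 0 °C, so the primary alcohol is formed without touching the stereocentre.

Step 9
Reactants: 17 tert-butyl (3S)-4-hydroxy-3-methylbutanoate; 18 methyl (triphenyl-λ5-phosphanylidene)acetate
Product: 20 6-tert-butyl 1-methyl (2E,4S)-4-methylhex-2-enedioate, via aldehyde 19 (not isolated)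
Conditions: Dess–Martin periodinane, NaHCO3, CH2Cl2, 0 °C to rt; then 18, rt
Reagents that add atoms: none
Why: Dess–Martin oxidation followed by Wittig olefination with the stabilised ylide should give the (E)-enoate, the α-branched aldehyde being trapped in the flask before it can epimerise.

Step 10
Reactants: 20 6-tert-butyl 1-methyl (2E,4S)-4-methylhex-2-enedioate
Product: 21 (3S,4E)-6-methoxy-3-methyl-6-oxohex-4-enoic acid
Conditions: TFA, CH2Cl2, 0 °C to rt
Reagents that add atoms: none
Why: Acidolysis of the tert-butyl ester (E1 loss of 2-methylpropene) should leave the methyl enoate intact.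

Step 11
Reactants: 21 (3S,4E)-6-methoxy-3-methyl-6-oxohex-4-enoic acid
Product: 22 methyl (2E,4S)-6-(ethylsulfanyl)-4-methyl-6-oxohex-2-enoate
Conditions: EtSH, EDC·HCl, DMAP (cat.), CH2Cl2, 0 °C to rt
Reagents that add atoms: ethanethiol CCS
Why: Steglich-type thioesterification (carbodiimide activation, DMAP acyl transfer) should give the S-ethyl thioester, the β-substituted enoate being a poor thia-Michael acceptor under these conditions.

Step 12
Reactants: 13 [(2E,4E,7R)-8-iodo-3,5,7-trimethylocta-2,4-dien-1-yl]benzene; 22 methyl (2E,4S)-6-(ethylsulfanyl)-4-methyl-6-oxohex-2-enoate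
Product: 24 methyl (2E,4S,8R,10E,12E)-4,8,10,12-tetramethyl-6-oxo-14-phenyltetradeca-2,10,12-trienoate, via alkylzinc iodide 23 (not isolated)
Conditions: Zn dust (activated with TMSCl and 1,2-dibromoethane), THF, 40 °C; then 22, PdCl2(PPh3)2 (cat.), toluene/THF, rt
Reagents that add atoms: none
Why: Fukuyama coupling, used as the known reaction type: Pd(0) inserts into the C(acyl)–S bond of 22, the primary alkylzinc iodide 23 transmetallates, and reductive elimination from the acyl(alkyl)palladium(II) forms the C6–C7 bond as a ketone. No ring is closed and no stereocentre is made; the C4 and C8 centres are β to the reacting carbons, bear no acidic hydrogen under these neutral conditions and should pass unchanged, as should the (E,E)-diene and the (E)-enoate. The selectivity the step needs is acyl transfer at C6 in preference to 1,4-addition to the enoate, attack on the methyl ester or over-addition to the new ketone, and it is secured by the low nucleophilicity of the organozinc and by oxidative addition being possible only at the thioester. Reductive elimination from the acylpalladium alkyl should be fast enough to outrun β-hydride elimination of the β-branched alkyl group. The ketone placed at C6 is what allows H2O2 to bridge C6 and C3 in steps 13 and 14, and the side chain has to be on C6 before the methyl group because axial attack on the later peroxycarbenium ion puts the incoming group trans to the C4 methyl.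

Step 13
Reactants: 24 methyl (2E,4S,8R,10E,12E)-4,8,10,12-tetramethyl-6-oxo-14-phenyltetradeca-2,10,12-trienoate
Product: 25 methyl (2E,4S,6RS,8R,10E,12E)-6-hydroperoxy-6-methoxy-4,8,10,12-tetramethyl-14-phenyltetradeca-2,10,12-trienoate
Conditions: urea–H2O2, Sc(OTf)3 (cat.), MeOH, rt
Reagents that add atoms: hydrogen peroxide (as its urea adduct) OO; methanol CO
Why: Lewis acid-catalysed hydroperoxyketalisation: Sc(OTf)3 activates the ketone (through the methoxy oxocarbenium ion in methanol) for capture by H2O2, a transformation precedented for 6-oxo-2-enoates, and metal-free H2O2 should not epoxidise the diene or the enoate.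

Step 14
Reactants: 25 methyl (2E,4S,6RS,8R,10E,12E)-6-hydroperoxy-6-methoxy-4,8,10,12-tetramethyl-14-phenyltetradeca-2,10,12-trienoate
Product: 26 methyl 2-[(3R,4S,6RS)-6-methoxy-4-methyl-6-[(2R,4E,6E)-2,4,6-trimethyl-8-phenylocta-4,6-dien-1-yl]-1,2-dioxan-3-yl]acetate
Conditions: Et2NH (cat.), CF3CH2OH, rt
Reagents that add atoms: none
Why: Intramolecular oxa-Michael addition (6-exo-trig) of the hydroperoxide to the enoate, in a protic fluorinated solvent that protonates the ester enolate at once; a chair transition state with the C4 methyl and the CH2CO2Me group equatorial, reinforced by reversibility, should set C3 as (R), trans to the C4 methyl.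

Step 15
Reactants: 26 methyl 2-[(3R,4S,6RS)-6-methoxy-4-methyl-6-[(2R,4E,6E)-2,4,6-trimethyl-8-phenylocta-4,6-dien-1-yl]-1,2-dioxan-3-yl]acetate
Product: 27 methyl 2-[(3R,4S,6R)-4,6-dimethyl-6-[(2R,4E,6E)-2,4,6-trimethyl-8-phenylocta-4,6-dien-1-yl]-1,2-dioxan-3-yl]acetate
Conditions: Me3Al (4 equiv), TMSOTf (1.2 equiv), CH2Cl2, −78 °C
Reagents that add atoms: trimethylaluminium C[Al](C)C
Why: Proposed new method: TMSOTf should silylate the exocyclic methoxy group of the cyclic peroxyketal and expel MeOSiMe3 to give the six-membered peroxycarbenium ion (C6=O1+), which the excess Me3Al methylates at C6; the closest known reaction types are the Lewis acid-mediated substitution of cyclic peroxyketals by allylsilanes and silyl enol ethers through peroxycarbenium ions and the Me3Al/TMSOTf C-methylation of cyclic ketals (organoaluminium C-alkylation is also known on cyclic acetals that carry an endoperoxide); by the axial-attack (chair-like transition state) model for six-membered oxocarbenium ions, the half-chair ion with the C3 and C4 substituents pseudo-equatorial should take up methyl axially, trans to the C4 methyl and cis to the C3 substituent, leaving the side chain equatorial, i.e. (6R), from either C6 epimer of 26.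

Step 16
Reactants: 27 methyl 2-[(3R,4S,6R)-4,6-dimethyl-6-[(2R,4E,6E)-2,4,6-trimethyl-8-phenylocta-4,6-dien-1-yl]-1,2-dioxan-3-yl]acetate
Product: 28 2-[(3R,4S,6R)-4,6-dimethyl-6-[(2R,4E,6E)-2,4,6-trimethyl-8-phenylocta-4,6-dien-1-yl]-1,2-dioxan-3-yl]acetic acid
Conditions: LiOH·H2O, THF/MeOH/H2O, 0 °C to rt; then 1 M HCl to pH 3, 0 °C
Reagents that add atoms: lithium hydroxide [Li+].[OH-]
Why: Saponification (BAc2) with LiOH is the standard way to free β-peroxy acids of this type; any retro-oxa-Michael opening should reclose to the same 3,4-trans ring, and the dialkyl peroxide and diene should tolerate cold dilute acid.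

Compound list
1 | (4S)-4-benzyl-3-propanoyl-1,3-oxazolidin-2-one | CCC(=O)N1[C@@H](Cc2ccccc2)COC1=O | starting material
2 | 3-bromoprop-1-yne (propargyl bromide) | C#CCBr | starting material
3 | (4S)-4-benzyl-3-[(2R)-2-methylpent-4-ynoyl]-1,3-oxazolidin-2-one | C#CC[C@@H](C)C(=O)N1[C@@H](Cc2ccccc2)COC1=O | intermediate
4 | (2R)-2-methylpent-4-yn-1-ol | C#CC[C@@H](C)CO | intermediate
5 | alkenylalane, [(1E,4R)-5-(dimethylalumanyloxy)-2,4-dimethylpent-1-en-1-yl]dimethylalumane | C[Al](C)OC[C@H](C)C/C(C)=C/[Al](C)C | intermediate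
6 | (2R,4E)-5-iodo-2,4-dimethylpent-4-en-1-ol | OC[C@H](C)C/C(C)=C/I | intermediate
7 | ethynyltrimethylsilane | C#C[Si](C)(C)C | starting material
8 | silylated enyne, (2R,4E)-2,4-dimethyl-7-(trimethylsilyl)hept-4-en-6-yn-1-ol | OC[C@H](C)C/C(C)=C/C#C[Si](C)(C)C | intermediate
9 | (2R,4E)-2,4-dimethylhept-4-en-6-yn-1-ol | OC[C@H](C)C/C(C)=C/C#C | intermediate
10 | benzyl chloride | ClCc1ccccc1 | starting material
11 | dienylalane, [(1E,3E,6R)-7-(dimethylalumanyloxy)-2,4,6-trimethylhepta-1,3-dien-1-yl]dimethylalumane | C[Al](C)OC[C@H](C)C/C(C)=C/C(C)=C/[Al](C)C | intermediate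
12 | (2R,4E,6E)-2,4,6-trimethyl-8-phenylocta-4,6-dien-1-ol | OC[C@H](C)C/C(C)=C/C(C)=C/Cc1ccccc1 | intermediate
13 | [(2E,4E,7R)-8-iodo-3,5,7-trimethylocta-2,4-dien-1-yl]benzene | IC[C@H](C)C/C(C)=C/C(C)=C/Cc1ccccc1 | intermediate
14 | (4R)-4-benzyl-3-propanoyl-1,3-oxazolidin-2-one | CCC(=O)N1[C@H](Cc2ccccc2)COC1=O | starting material
15 | tert-butyl bromoacetate | CC(C)(C)OC(=O)CBr | starting material
16 | tert-butyl (3S)-4-[(4R)-4-benzyl-2-oxo-1,3-oxazolidin-3-yl]-3-methyl-4-oxobutanoate | CC(C)(C)OC(=O)C[C@H](C)C(=O)N1[C@H](Cc2ccccc2)COC1=O | intermediate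
17 | tert-butyl (3S)-4-hydroxy-3-methylbutanoate | CC(C)(C)OC(=O)C[C@H](C)CO | intermediate
18 | methyl (triphenyl-λ5-phosphanylidene)acetate | COC(=O)C=P(c1ccccc1)(c1ccccc1)c1ccccc1 | starting material
19 | aldehyde, tert-butyl (3S)-3-methyl-4-oxobutanoate | CC(C)(C)OC(=O)C[C@H](C)C=O | intermediate
20 | 6-tert-butyl 1-methyl (2E,4S)-4-methylhex-2-enedioate | CC(C)(C)OC(=O)C[C@H](C)/C=C/C(=O)OC | intermediate
21 | (3S,4E)-6-methoxy-3-methyl-6-oxohex-4-enoic acid | OC(=O)C[C@H](C)/C=C/C(=O)OC | intermediate
22 | methyl (2E,4S)-6-(ethylsulfanyl)-4-methyl-6-oxohex-2-enoate | CCSC(=O)C[C@H](C)/C=C/C(=O)OC | intermediate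
23 | alkylzinc iodide, iodo[(2R,4E,6E)-2,4,6-trimethyl-8-phenylocta-4,6-dien-1-yl]zinc | I[Zn]C[C@H](C)C/C(C)=C/C(C)=C/Cc1ccccc1 | intermediate
24 | methyl (2E,4S,8R,10E,12E)-4,8,10,12-tetramethyl-6-oxo-14-phenyltetradeca-2,10,12-trienoate | COC(=O)/C=C/[C@@H](C)CC(=O)C[C@H](C)C/C(C)=C/C(C)=C/Cc1ccccc1 | intermediate
25 | methyl (2E,4S,6RS,8R,10E,12E)-6-hydroperoxy-6-methoxy-4,8,10,12-tetramethyl-14-phenyltetradeca-2,10,12-trienoate | COC(=O)/C=C/[C@@H](C)CC(OC)(OO)C[C@H](C)C/C(C)=C/C(C)=C/Cc1ccccc1 | intermediate
26 | methyl 2-[(3R,4S,6RS)-6-methoxy-4-methyl-6-[(2R,4E,6E)-2,4,6-trimethyl-8-phenylocta-4,6-dien-1-yl]-1,2-dioxan-3-yl]acetate | CC(=C\Cc1ccccc1)/C=C(\C)C[C@@H](C)CC1(OC)C[C@H](C)[C@@H](CC(=O)OC)OO1 | intermediate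
27 | methyl 2-[(3R,4S,6R)-4,6-dimethyl-6-[(2R,4E,6E)-2,4,6-trimethyl-8-phenylocta-4,6-dien-1-yl]-1,2-dioxan-3-yl]acetate | CC(=C\Cc1ccccc1)/C=C(\C)C[C@@H](C)C[C@]1(C)C[C@H](C)[C@@H](CC(=O)OC)OO1 | intermediate
28 | 2-[(3R,4S,6R)-4,6-dimethyl-6-[(2R,4E,6E)-2,4,6-trimethyl-8-phenylocta-4,6-dien-1-yl]-1,2-dioxan-3-yl]acetic acid | CC(=C\Cc1ccccc1)/C=C(\C)C[C@@H](C)C[C@]1(C)C[C@H](C)[C@@H](CC(=O)O)OO1 | target

Total step count: 16 steps.
Longest linear sequence: 11 steps (steps 1–6, then 12–16).

Steps most likely to fail

Step 15 (Proposed new method). The Lewis acid may ionise the ring C6–O1 bond instead of the exocyclic C6–OMe bond, or trigger a Hock/Criegee-type fragmentation. The organoaluminium may reduce the O–O bond. The peroxycarbenium ion may be captured by the C10=C11 alkene of the side chain (cation–olefin cyclisation) before methyl transfer, or the facial selectivity may be poor. The fallback uses known chemistry, sets out from ketone 24 and comes back at 27. Chemoselective Takai–Lombardo methylenation (Zn, CH2Br2, TiCl4) of the ketone would give methyl (2E,4S,8S,10E,12E)-4,8,10,12-tetramethyl-6-methylidene-14-phenyltetradeca-2,10,12-trienoate F1 (the 8S descriptor reflects only a change in CIP priorities). Mukaiyama–Isayama hydroperoxysilylation (Co(thd)2, O2, Et3SiH) of the 1,1-disubstituted alkene would give the tertiary silyl peroxide methyl (2E,4S,6RS,8R,10E,12E)-4,6,8,10,12-pentamethyl-14-phenyl-6-[(triethylsilyl)peroxy]tetradeca-2,10,12-trienoate F2. TBAF would then free the hydroperoxide, which closes onto the enoate in the same flask to give 27 and its C6 epimer methyl 2-[(3R,4S,6S)-4,6-dimethyl-6-[(2R,4E,6E)-2,4,6-trimethyl-8-phenylocta-4,6-dien-1-yl]-1,2-dioxan-3-yl]acetate F3, to be separated by chromatography. This fallback gives no control at C6 and relies on the terminal methylidene reacting faster than the trisubstituted diene.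

Step 13. The Lewis acid in methanol may add solvent or peroxide to the acid-sensitive conjugated diene or shift its double bonds. The hindered ketone may convert incompletely or go on to a gem-dihydroperoxide. The fallback sets out from 24 and comes back at 25, and separates ketal formation from peroxide introduction. 24 would first be converted (HC(OMe)3, PPTS, MeOH) into the dimethyl ketal methyl (2E,4S,8R,10E,12E)-6,6-dimethoxy-4,8,10,12-tetramethyl-14-phenyltetradeca-2,10,12-trienoate F4. One methoxy group would then be exchanged for OOH by transketalisation with anhydrous ethereal H2O2 and a trace of PPTS at 0 °C to give 25, so that no metal Lewis acid is present together with the peroxide.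

Step 12. Zinc insertion into the β-branched iodide may be slow or accompanied by Wurtz-type homocoupling or protonation. At palladium, β-hydride elimination or decarbonylation may compete with reductive elimination. The fallback sets out from acid 21 (with iodide 13) and comes back at 24, and avoids a preformed organometallic. 21 would be converted (2,2'-dipyridyl disulfide, PPh3) into the S-2-pyridyl thioester methyl (2E,4S)-4-methyl-6-oxo-6-(pyridin-2-ylsulfanyl)hex-2-enoate F5. This would be joined to 13 by nickel-catalysed reductive cross-electrophile coupling (NiCl2·glyme, 4,4'-di-tert-butyl-2,2'-bipyridine, Mn, DMA) to give 24.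

Further compounds
F1 | step 15 | methyl (2E,4S,8S,10E,12E)-4,8,10,12-tetramethyl-6-methylidene-14-phenyltetradeca-2,10,12-trienoate | COC(=O)/C=C/[C@@H](C)CC(=C)C[C@H](C)C/C(C)=C/C(C)=C/Cc1ccccc1
F2 | step 15 | methyl (2E,4S,6RS,8R,10E,12E)-4,6,8,10,12-pentamethyl-14-phenyl-6-[(triethylsilyl)peroxy]tetradeca-2,10,12-trienoate | COC(=O)/C=C/[C@@H](C)CC(C)(OO[Si](CC)(CC)CC)C[C@H](C)C/C(C)=C/C(C)=C/Cc1ccccc1
F3 | step 15 | methyl 2-[(3R,4S,6S)-4,6-dimethyl-6-[(2R,4E,6E)-2,4,6-trimethyl-8-phenylocta-4,6-dien-1-yl]-1,2-dioxan-3-yl]acetate | CC(=C\Cc1ccccc1)/C=C(\C)C[C@@H](C)C[C@@]1(C)C[C@H](C)[C@@H](CC(=O)OC)OO1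
F4 | step 13 | methyl (2E,4S,8R,10E,12E)-6,6-dimethoxy-4,8,10,12-tetramethyl-14-phenyltetradeca-2,10,12-trienoate | COC(=O)/C=C/[C@@H](C)CC(OC)(OC)C[C@H](C)C/C(C)=C/C(C)=C/Cc1ccccc1
F5 | step 12 | methyl (2E,4S)-4-methyl-6-oxo-6-(pyridin-2-ylsulfanyl)hex-2-enoate | COC(=O)/C=C/[C@@H](C)CC(=O)Sc1ccccn1
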